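| flask | substrate | gas | remark | time |
|---|---|---|---|---|
| green | 3.9 mM | 0.63 mM (held) | run made earlier |  |
| amber | 61 mM | 0.63 mM (held) | run made earlier |  |
| Thursday's | 20 mM | 0.63 mM (held) |  | 2.5 h |
| Sunday's | 6.0 mM | 0.63 mM (held) |  | 2.5 h |
| Friday's | 30 mM | 0.63 mM (held) |  | 2.5 h |
| Tuesday's | 80 mM | 0.63 mM (held) |  | 2.5 h |

| run | time / h | target / % | side product A / % |
|---|---|---|---|
| green | 0.333 | 42 | 52 |
| green | 0.833 | 42 | 52 |
| green | 1.50 | 41 | 54 |
| green | 2.50 | 42 | 49 |
| amber | 0.333 | 15 | 28 |
| amber | 0.833 | 15 | 26 |
| amber | 1.50 | 10 | 34 |
| amber | 2.50 | 12 | 32 |

(scatter of a reading: 2 percentage points)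

* ranking by share of target in all that became target or side product A or side product B, from high to low, at 2.5 h (Thursday's / Sunday's / Friday's / Tuesday's)
* the share of target in all that became target or side product A or side product B of the flask you put first, at 2.5 h
* the share of target in all that became target or side product A or side product B of the flask you put last, at 2.5 h

- a species is counted by the substrate in it: one side product B counts as two
- at the start none of reagent is dissolved
- the numbers in the tables scatter with a standard deviation of 2 percentage points
- candidate steps: substrate -> side product A; substrate + reagent -> target; 2 substrate -> side product B; gas <-> reagent; 2 reagent -> homo dimer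

The easy step is a subtraction. The sum of target and side product A stays within its scatter from 0.333 h on in green and in amber, so I take both runs as finished and count as side product B whatever target and side product A don't hold. Together those two hold 93.5% of the charge in green and 43.0% in amber.

Side product B takes two substrate per turn, the other products one, so I let its ratio to those two grow in proportion to the charge. Amber then gives the crossing charge, the charge at which side product B takes as much as target and side product A together: 46.0 mM. For green this rule puts side product B at 7.81% of the charge, and the subtraction reads 6.50%.

Tuesday's looks like amber, but its charge is 1.31 times amber's, and both charges stand above the crossing charge. Target's part of target and side product A together reads 44.7% in green and 30.2% in amber, less than in green. Keeping amber's part, I reckon 11.0% target for Tuesday's, below amber's 13.0%. Keeping green's part, I reckon 39.5% for Sunday's, whose charge lies below the crossing charge.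

The forecast says Sunday's > Thursday's > Friday's > Tuesday's, with 39% (35% to 42%) first and 10% (7% to 12.5%) last: “Selectivity falls monotonically with charge.” My first and last flask are the same as its own, and my last value stands above its 10%.

The simulation gives Sunday's > Thursday's > Friday's > Tuesday's, with 39.0% first and 11.3% last.

    substrate → side product A (k = 0.180 min⁻¹)
    substrate + reagent → target (k = 300 M⁻¹ min⁻¹)
    2 substrate → side product B (k = 6.30 M⁻¹ min⁻¹)
    gas ⇌ reagent, rate k4*(csat - [reagent]) (kL = 4.40 min⁻¹)
    2 reagent → homo dimer (k = 420 M⁻¹ min⁻¹)

Left ten times as long, Tuesday's still shows 11.3%. Its charge is 1.74 crossing charges, which puts side product B at 63.5% of the charge, and the flask holds 60.9%. The neighbour of Tuesday's charged with 140 mM stands at 3.04 crossing charges, which puts side product B at 75.3%, and that flask holds 72.1%.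

The data come from a simulation from invented constants; noise was put on by code.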